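**Retrosynthetic overview**
1. Target 9 ⇒ chalcane-flavan nonaphenol 8: the dihydrofuran ring is closed last, by dehydrative aryl-ether formation on the phloroglucinol ring with the carbinol C–O bond retained.
2. 8 ⇒ octabenzyl (2S,3R)-alcohol 7 ⇒ α,α-diaryl ketone 6: both upper-half stereocentres are set in one dynamic kinetic resolution hydrogenation.
3. Key disconnection 6 ⇒ 4 + 3: the C8–Cα bond joins the nucleophilic C8 of tetra-O-benzylcatechin 3 to the α-carbon of flavan-3-one 4, made electrophilic as an enolonium ion by Lewis-acid opening of the pyran C2–O1 bond.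
4. 3 and 4 ⇒ (+)-catechin 1 (benzylation, then Dess–Martin oxidation). The lower chroman ring comes intact from the chiral pool, the upper pyran ring is opened in the key step, and the dihydrobenzofuran ring is formed last.

Assumption: the target is taken exactly as drawn, that is (2R,3S)-catechin linked through C8 to an (R)-diarylmethine carbon bearing a (2S)-4,6-dihydroxy-2,3-dihydrobenzofuran-2-yl group; (+)-catechin is the commercial source of both halves.

**Step 1**
Reactants: 1 (+)-catechin; 2 benzyl bromide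
Product: 3 5,7,3',4'-tetra-O-benzyl-(+)-catechin, (2R,3S)-5,7-bis(benzyloxy)-2-[3,4-bis(benzyloxy)phenyl]chroman-3-ol
Conditions: BnBr (4.4 equiv), K2CO3 (5 equiv), DMF, 0 °C to rt, Ar
Reagents that add atoms: benzyl bromide (compound 2), BrCc1ccccc1
Why: Williamson ether synthesis in which the weak base alkylates the four phenols selectively over the secondary alcohol and leaves both stereocentres untouched.

**Step 2**
Reactants: 3 5,7,3',4'-tetra-O-benzyl-(+)-catechin
Product: 4 (2R)-5,7-bis(benzyloxy)-2-[3,4-bis(benzyloxy)phenyl]chroman-3-one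
Conditions: Dess–Martin periodinane (1.5 equiv), CH2Cl2, 0 °C to rt; crude ketone used at once
Reagents that add atoms: none
Why: Dess–Martin oxidation of the secondary alcohol under near-neutral conditions gives the flavan-3-one, whose C2 configuration is irrelevant because that centre is erased in step 3.

**Step 3 (key step)**
Reactants: 4 (2R)-5,7-bis(benzyloxy)-2-[3,4-bis(benzyloxy)phenyl]chroman-3-one; 3 5,7,3',4'-tetra-O-benzyl-(+)-catechin
Product: 6 1-[2-hydroxy-4,6-bis(benzyloxy)phenyl]-3-[3,4-bis(benzyloxy)phenyl]-3-{(2R,3S)-5,7-bis(benzyloxy)-2-[3,4-bis(benzyloxy)phenyl]-3-hydroxychroman-8-yl}propan-2-one (about 1:1 mixture of C3 epimers), via ring-opened enolonium zwitterion 5 (not isolated)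
Conditions: 3 (3 equiv, excess recovered), Sc(OTf)3 (20 mol %), HFIP/CH2Cl2 (1:4), slow addition of 4, −20 to 0 °C; Et3N quench
Reagents that add atoms: none
Why: Proposed new method: bidentate coordination of Sc(OTf)3 to the C3 carbonyl and O1 of 4 in the ionising solvent HFIP should heterolyse the benzylic C2–O1 bond to the α-keto 4-benzyloxybenzyl cation 5 (an enolonium ion, in equilibrium with its 2-hydroxyallyl form by enolisation toward C4), which C8 of 3 (the usual nucleophilic site of this arene, whose own pyran ring tolerates such Lewis acids) attacks at the less hindered monoaryl terminus, attack at the other terminus being disfavoured by two di-ortho-substituted aryl groups and reversible, so that an arene carbon and a ketone α-carbon, both innately nucleophilic, are joined in a Friedel–Crafts α-arylation; the closest known reactions are acid-catalysed Friedel–Crafts substitutions of benzoin-type α-oxy ketones, oxyallyl-cation arylations of α-sulfonyloxy ketones in fluorinated alcohols and the acid-induced C2–O1 cleavage of flavan ethers; the new stereocentre forms unselectively and is left labile for step 4.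

**Step 4**
Reactants: 6 1-[2-hydroxy-4,6-bis(benzyloxy)phenyl]-3-[3,4-bis(benzyloxy)phenyl]-3-{(2R,3S)-5,7-bis(benzyloxy)-2-[3,4-bis(benzyloxy)phenyl]-3-hydroxychroman-8-yl}propan-2-one (C3 epimers)
Product: 7 (2S,3R)-1-[2-hydroxy-4,6-bis(benzyloxy)phenyl]-3-[3,4-bis(benzyloxy)phenyl]-3-{(2R,3S)-5,7-bis(benzyloxy)-2-[3,4-bis(benzyloxy)phenyl]-3-hydroxychroman-8-yl}propan-2-ol
Conditions: RuCl2[(R)-xylbinap][(R)-daipen] (2 mol %), KOt-Bu (1.5 equiv), H2 (10 atm), i-PrOH/THF (2:1), 25 °C; cold 1 M HCl work-up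
Reagents that add atoms: none
Why: Dynamic kinetic resolution by Noyori-type bifunctional ketone hydrogenation, in which KOt-Bu rapidly epimerises the doubly benzylic α-carbon, the (R,R)-catalyst delivers hydride to the Re face of the carbonyl (diarylmethyl group as the large substituent, by the quadrant model) and consumes the Felkin–Anh-matched (3R)-epimer fastest (hydride anti to the bulky chromanyl ring), so C2 (S) and C3 (R) are set together while the benzyl ethers survive.

**Step 5**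
Reactants: 7 (2S,3R)-1-[2-hydroxy-4,6-bis(benzyloxy)phenyl]-3-[3,4-bis(benzyloxy)phenyl]-3-{(2R,3S)-5,7-bis(benzyloxy)-2-[3,4-bis(benzyloxy)phenyl]-3-hydroxychroman-8-yl}propan-2-ol
Product: 9 (2R,3S)-2-(3,4-dihydroxyphenyl)-8-{(R)-(3,4-dihydroxyphenyl)[(2S)-4,6-dihydroxy-2,3-dihydro-1-benzofuran-2-yl]methyl}chroman-3,5,7-triol (target CNP0280971.2), via chalcane-flavan nonaphenol 8 (not isolated)
Conditions: H2 (1 atm), Pd(OH)2/C, 1,4-dioxane/H2O (9:1), rt; filter under Ar; then aq HCl (to 0.05 M), 70 °C, HPLC control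
Reagents that add atoms: none
Why: Hydrogenolysis frees all eight phenols, and mild acid then drives a biomimetic dehydrative etherification in which the 2,4,6-trihydroxyphenyl ring reacts through its keto tautomer with the neighbouring secondary alcohol (hemiketal formation, then rearomatising loss of water), so the carbinol C–O bond is never broken and C2 of the new 5-membered ring keeps the (S) configuration (known analogue: acid-catalysed O-alkylation of phloroglucinol by alcohols).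

**Compound list**
1 | (+)-catechin, (2R,3S)-2-(3,4-dihydroxyphenyl)chroman-3,5,7-triol | Oc1cc(O)c2c(c1)O[C@H](c1ccc(O)c(O)c1)[C@@H](O)C2 | starting material
2 | benzyl bromide | BrCc1ccccc1 | starting material
3 | 5,7,3',4'-tetra-O-benzyl-(+)-catechin, (2R,3S)-5,7-bis(benzyloxy)-2-[3,4-bis(benzyloxy)phenyl]chroman-3-ol | c1ccccc1COc1cc(OCc2ccccc2)c2c(c1)O[C@H](c1ccc(OCc3ccccc3)c(OCc3ccccc3)c1)[C@@H](O)C2 | intermediate
4 | (2R)-5,7-bis(benzyloxy)-2-[3,4-bis(benzyloxy)phenyl]chroman-3-one | c1ccccc1COc1cc(OCc2ccccc2)c2c(c1)O[C@H](c1ccc(OCc3ccccc3)c(OCc3ccccc3)c1)C(=O)C2 | intermediate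
5 | ring-opened enolonium zwitterion: 3,5-bis(benzyloxy)-2-{3-[3,4-bis(benzyloxy)phenyl]-2-oxopropyl}phenolate (scandium-bound) with the cationic centre at the benzylic C3 of the side chain | [O-]c1cc(OCc2ccccc2)cc(OCc2ccccc2)c1CC(=O)[CH+]c1ccc(OCc2ccccc2)c(OCc2ccccc2)c1 | intermediate (not isolated)
6 | 1-[2-hydroxy-4,6-bis(benzyloxy)phenyl]-3-[3,4-bis(benzyloxy)phenyl]-3-{(2R,3S)-5,7-bis(benzyloxy)-2-[3,4-bis(benzyloxy)phenyl]-3-hydroxychroman-8-yl}propan-2-one, C3 epimer mixture | Oc1cc(OCc2ccccc2)cc(OCc2ccccc2)c1CC(=O)C(c1ccc(OCc2ccccc2)c(OCc2ccccc2)c1)c1c(OCc2ccccc2)cc(OCc2ccccc2)c2c1O[C@H](c1ccc(OCc3ccccc3)c(OCc3ccccc3)c1)[C@@H](O)C2 | intermediate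
7 | (2S,3R)-1-[2-hydroxy-4,6-bis(benzyloxy)phenyl]-3-[3,4-bis(benzyloxy)phenyl]-3-{(2R,3S)-5,7-bis(benzyloxy)-2-[3,4-bis(benzyloxy)phenyl]-3-hydroxychroman-8-yl}propan-2-ol | Oc1cc(OCc2ccccc2)cc(OCc2ccccc2)c1C[C@H](O)[C@H](c1ccc(OCc2ccccc2)c(OCc2ccccc2)c1)c1c(OCc2ccccc2)cc(OCc2ccccc2)c2c1O[C@H](c1ccc(OCc3ccccc3)c(OCc3ccccc3)c1)[C@@H](O)C2 | intermediate
8 | chalcane-flavan nonaphenol, (2S,3R)-3-(3,4-dihydroxyphenyl)-3-[(2R,3S)-2-(3,4-dihydroxyphenyl)-3,5,7-trihydroxychroman-8-yl]-1-(2,4,6-trihydroxyphenyl)propan-2-ol | Oc1cc(O)cc(O)c1C[C@H](O)[C@H](c1ccc(O)c(O)c1)c1c(O)cc(O)c2c1O[C@H](c1ccc(O)c(O)c1)[C@@H](O)C2 | intermediate (not isolated)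
9 | (2R,3S)-2-(3,4-dihydroxyphenyl)-8-{(R)-(3,4-dihydroxyphenyl)[(2S)-4,6-dihydroxy-2,3-dihydro-1-benzofuran-2-yl]methyl}chroman-3,5,7-triol | Oc1cc(O)c2c(c1)O[C@H]([C@H](c1ccc(O)c(O)c1)c1c(O)cc(O)c3c1O[C@H](c1ccc(O)c(O)c1)[C@@H](O)C3)C2 | target

**Step count and risks**
Total steps: 5. Longest linear sequence: 5 (1 → 3 → 4 → 6 → 7 → 9; compound 3 also serves as the second reactant of step 3).

Steps most likely to fail:

Step 3. Ionisation may be sluggish, attack may occur at the wrong allyl terminus, or 6 may cyclodehydrate to a benzofuran under acid. Fallback: the polarity of the arene is inverted instead of that of the ketone, under basic conditions. It sets out from 4 and 3. SmI2 (2.2 equiv) in THF/MeOH at −78 °C cleaves the α-aryloxy ketone bond of 4 reductively to 1-[2-hydroxy-4,6-bis(benzyloxy)phenyl]-3-[3,4-bis(benzyloxy)phenyl]propan-2-one F1. N-Bromosuccinimide in CH2Cl2 at −78 °C brominates 3 at C8 to (2R,3S)-8-bromo-5,7-bis(benzyloxy)-2-[3,4-bis(benzyloxy)phenyl]chroman-3-ol F2. Pd(OAc)2/P(t-Bu)3 with NaOt-Bu in THF at 60 °C then α-arylates the enolate of F1 with F2 at its less hindered, more acidic methylene (next to the 3,4-bis(benzyloxy)phenyl ring). The fallback comes back to the route at 6.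

Step 4. The catalyst may discriminate the faces of this hindered dialkyl-type ketone poorly, or in the opposite sense. Fallback: substrate-controlled reduction with resolution and recycling instead of catalyst-controlled dynamic resolution. It sets out from 6, whose epimers are separated by chromatography into the (3R)-epimer of 6 F3 and the (3S)-epimer of 6 F4. F3 is reduced with LiBH(s-Bu)3 in THF at −78 °C, which is non-epimerising and Felkin–Anh selective, and comes back to the route at 7. F4 is re-equilibrated to the 1:1 mixture 6 with DBU in CH2Cl2 and recycled.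

Step 5. The carbinol could instead close onto the C7 oxygen position of the flavan ring A, or the diarylmethine–C8 bond could suffer acid cleavage. Fallback: regiospecific ring closure at the benzyl stage, using the single free phenol of ring A. It sets out from 7. PhNTf2 and K2CO3 in DMF give the aryl triflate of 7 F5. Pd(OAc)2/t-BuXPhos with Cs2CO3 in toluene at 80 °C effects intramolecular C–O coupling of the secondary alcohol, with retention at the carbinol, to the octa-O-benzyl ether of the target F6. Hydrogenolysis with H2 and Pd(OH)2/C in THF/MeOH comes back to the route at 9.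

**Further compounds**
F1 | step 3 | 1-[2-hydroxy-4,6-bis(benzyloxy)phenyl]-3-[3,4-bis(benzyloxy)phenyl]propan-2-one | Oc1cc(OCc2ccccc2)cc(OCc2ccccc2)c1CC(=O)Cc1ccc(OCc2ccccc2)c(OCc2ccccc2)c1
F2 | step 3 | (2R,3S)-8-bromo-5,7-bis(benzyloxy)-2-[3,4-bis(benzyloxy)phenyl]chroman-3-ol | Brc1c(OCc2ccccc2)cc(OCc2ccccc2)c2c1O[C@H](c1ccc(OCc3ccccc3)c(OCc3ccccc3)c1)[C@@H](O)C2
F3 | step 4 | (3R)-epimer of 6, (3R)-1-[2-hydroxy-4,6-bis(benzyloxy)phenyl]-3-[3,4-bis(benzyloxy)phenyl]-3-{(2R,3S)-5,7-bis(benzyloxy)-2-[3,4-bis(benzyloxy)phenyl]-3-hydroxychroman-8-yl}propan-2-one | Oc1cc(OCc2ccccc2)cc(OCc2ccccc2)c1CC(=O)[C@H](c1ccc(OCc2ccccc2)c(OCc2ccccc2)c1)c1c(OCc2ccccc2)cc(OCc2ccccc2)c2c1O[C@H](c1ccc(OCc3ccccc3)c(OCc3ccccc3)c1)[C@@H](O)C2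
F4 | step 4 | (3S)-epimer of 6, (3S)-1-[2-hydroxy-4,6-bis(benzyloxy)phenyl]-3-[3,4-bis(benzyloxy)phenyl]-3-{(2R,3S)-5,7-bis(benzyloxy)-2-[3,4-bis(benzyloxy)phenyl]-3-hydroxychroman-8-yl}propan-2-one | Oc1cc(OCc2ccccc2)cc(OCc2ccccc2)c1CC(=O)[C@@H](c1ccc(OCc2ccccc2)c(OCc2ccccc2)c1)c1c(OCc2ccccc2)cc(OCc2ccccc2)c2c1O[C@H](c1ccc(OCc3ccccc3)c(OCc3ccccc3)c1)[C@@H](O)C2
F5 | step 5 | aryl triflate of 7, 3,5-bis(benzyloxy)-2-[(2S,3R)-3-[3,4-bis(benzyloxy)phenyl]-3-{(2R,3S)-5,7-bis(benzyloxy)-2-[3,4-bis(benzyloxy)phenyl]-3-hydroxychroman-8-yl}-2-hydroxypropyl]phenyl trifluoromethanesulfonate | FC(F)(F)S(=O)(=O)Oc1cc(OCc2ccccc2)cc(OCc2ccccc2)c1C[C@H](O)[C@H](c1ccc(OCc2ccccc2)c(OCc2ccccc2)c1)c1c(OCc2ccccc2)cc(OCc2ccccc2)c2c1O[C@H](c1ccc(OCc3ccccc3)c(OCc3ccccc3)c1)[C@@H](O)C2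
F6 | step 5 | octa-O-benzyl ether of the target, (2R,3S)-5,7-bis(benzyloxy)-2-[3,4-bis(benzyloxy)phenyl]-8-{(R)-[3,4-bis(benzyloxy)phenyl][(2S)-4,6-bis(benzyloxy)-2,3-dihydro-1-benzofuran-2-yl]methyl}chroman-3-ol | c1ccccc1COc1cc(OCc2ccccc2)c2c(c1)O[C@H]([C@H](c1ccc(OCc3ccccc3)c(OCc3ccccc3)c1)c1c(OCc3ccccc3)cc(OCc3ccccc3)c3c1O[C@H](c1ccc(OCc4ccccc4)c(OCc4ccccc4)c1)[C@@H](O)C3)C2
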